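The route rests on disconnecting C1 of ring B twice: C1–C2 and C1–aryl. C1 is doubly benzylic and sits ortho to the C8 methoxy and para to the C6 methoxy group of ring A, so it can serve first as a ring A aldehyde carbon and then as a stabilised cation. In one operation a Lewis acid lets a tethered allylsilane close ring B at C1–C2 and then lets 2,6-dimethoxyphenol add through its para carbon at C1, setting C1 and C2 from the auxiliary-derived C3. The precursor is a ring A benzaldehyde carrying an (S)-2-(benzyloxymethyl)-5-(trimethylsilyl)pent-3-enyl chain ortho to the formyl group; the vinyl group left at C2 is the masked sulfated arm.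

Key step: step 11

Assumption: the target is drawn as the free hydrogen sulfate, so it is carried as its sodium salt and the acid is released only in the last operation.
Remark: the cross-metathesis should give mainly the E allylsilane; the alkene geometry is not transferred to any stereocentre in step 11, so any Z isomer should converge on the same product.

Step 1
Reactants: 1 syringaldehyde
Product: 2 4-(benzyloxy)-3,5-dimethoxybenzaldehyde
Conditions: BnBr, K2CO3, DMF, 60 °C
Reagents that add atoms: benzyl bromide, BrCc1ccccc1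
Why: Williamson etherification of the acidic phenol; the benzyl ether is chosen because it tolerates every later step and leaves by hydrogenolysis at the end.

Step 2
Reactants: 2 4-(benzyloxy)-3,5-dimethoxybenzaldehyde
Product: 3 4-(benzyloxy)-2-bromo-3,5-dimethoxybenzaldehyde
Conditions: NBS, MeCN, 50 °C, dark
Reagents that add atoms: N-bromosuccinimide, O=C1CCC(=O)N1Br
Why: Electrophilic aromatic bromination; the two free positions are equivalent and each is ortho and para to a methoxy group, the formyl group and the first bromine slow a second substitution, and the benzyl ring is far less activated.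

Step 3
Reactants: 3 4-(benzyloxy)-2-bromo-3,5-dimethoxybenzaldehyde
Product: 4 [4-(benzyloxy)-2-bromo-3,5-dimethoxyphenyl]methanol
Conditions: NaBH4, MeOH/THF, 0 °C
Reagents that add atoms: none
Why: Borohydride reduction of the aldehyde; aryl bromide and benzyl ether are inert.

Step 4
Reactants: 4 [4-(benzyloxy)-2-bromo-3,5-dimethoxyphenyl]methanol
Product: 5 4-(benzyloxy)-2-bromo-1-(bromomethyl)-3,5-dimethoxybenzene
Conditions: PBr3, CH2Cl2, 0 °C
Reagents that add atoms: phosphorus tribromide, BrP(Br)Br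
Why: Conversion of an electron-rich benzylic alcohol into the bromide through its phosphite ester, fast at 0 °C so that the aryl benzyl ether is not cleaved; the bromide is used directly.

Step 5
Reactants: 6 (S)-4-benzyloxazolidin-2-one; 7 (E)-but-2-enoyl chloride
Product: 9 (S)-4-benzyl-3-[(E)-but-2-enoyl]oxazolidin-2-one, via lithium oxazolidinide 8 (not isolated)
Conditions: n-BuLi, THF, −78 °C; then 7, −78 → 0 °C
Reagents that add atoms: none
Why: N-acylation of the lithiated oxazolidinone by the acid chloride (loading of the Evans auxiliary); the auxiliary stereocentre is not touched.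

Step 6
Reactants: 9 (S)-4-benzyl-3-[(E)-but-2-enoyl]oxazolidin-2-one; 5 4-(benzyloxy)-2-bromo-1-(bromomethyl)-3,5-dimethoxybenzene
Product: 11 (S)-4-benzyl-3-[(S)-2-{[4-(benzyloxy)-2-bromo-3,5-dimethoxyphenyl]methyl}but-3-enoyl]oxazolidin-2-one, via sodium dienolate 10 (not isolated)
Conditions: NaN(SiMe3)2, THF, −78 °C; then 5, −78 → −30 °C
Reagents that add atoms: none
Why: Evans alkylation in its deconjugative form: γ-deprotonation gives the chelated Z(O)-dienolate, which the reactive benzylic bromide alkylates at the α-carbon on the face opposite the C4 benzyl group of the auxiliary, setting the future C3 (S in 11) and leaving the vinyl group whose inner carbon becomes C2.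

Step 7
Reactants: 11 (S)-4-benzyl-3-[(S)-2-{[4-(benzyloxy)-2-bromo-3,5-dimethoxyphenyl]methyl}but-3-enoyl]oxazolidin-2-one
Product: 12 (S)-2-{[4-(benzyloxy)-2-bromo-3,5-dimethoxyphenyl]methyl}but-3-en-1-ol
Conditions: LiBH4, H2O (1 equiv), Et2O, 0 °C
Reagents that add atoms: none
Why: Reductive cleavage of the auxiliary by hydride attack on the exocyclic imide carbonyl gives the primary alcohol (future C3a) and returns 6; the α-hydrogen is not removed under these conditions, and aryl bromide and alkene do not react.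

Step 8
Reactants: 12 (S)-2-{[4-(benzyloxy)-2-bromo-3,5-dimethoxyphenyl]methyl}but-3-en-1-ol
Product: 13 4-(benzyloxy)-1-[(S)-2-(benzyloxymethyl)but-3-en-1-yl]-2-bromo-3,5-dimethoxybenzene
Conditions: NaH, BnBr, n-Bu4NI (cat.), THF, 0 °C → rt
Reagents that add atoms: benzyl bromide, BrCc1ccccc1
Why: Williamson etherification; the C3a oxygen must carry no hydrogen in step 11, where a free hydroxyl would trap the C1 cation, and benzyl leaves with the other benzyl groups at the end.

Step 9
Reactants: 13 4-(benzyloxy)-1-[(S)-2-(benzyloxymethyl)but-3-en-1-yl]-2-bromo-3,5-dimethoxybenzene; 14 allyltrimethylsilane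
Product: 15 4-(benzyloxy)-1-[(S,E)-2-(benzyloxymethyl)-5-(trimethylsilyl)pent-3-en-1-yl]-2-bromo-3,5-dimethoxybenzene
Conditions: 14 (4 equiv), RuCl2(=CHPh)(PCy3)(H2IMes) (second-generation Grubbs catalyst, 5 mol %), CH2Cl2, 40 °C
Reagents that add atoms: none
Why: Olefin cross-metathesis: the branched terminal alkene of 13 homodimerises slowly while excess 14 (and its own dimer) delivers the silylmethyl-substituted alkylidene, which should give mainly the E allylsilane without touching the allylic stereocentre, the aryl bromide or the benzyl ethers.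

Step 10
Reactants: 15 4-(benzyloxy)-1-[(S,E)-2-(benzyloxymethyl)-5-(trimethylsilyl)pent-3-en-1-yl]-2-bromo-3,5-dimethoxybenzene
Product: 17 3-(benzyloxy)-6-[(S,E)-2-(benzyloxymethyl)-5-(trimethylsilyl)pent-3-en-1-yl]-2,4-dimethoxybenzaldehyde, via aryllithium 16 (not isolated)
Conditions: n-BuLi, THF, −78 °C; then DMF, −78 → 0 °C; H2O
Reagents that add atoms: N,N-dimethylformamide, CN(C)C=O
Why: Bromine–lithium exchange at −78 °C is much faster than deprotonation or addition elsewhere, and the aryllithium is formylated by DMF (Bouveault aldehyde synthesis), installing C1; allylsilane and benzyl ethers are inert at this temperature.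

Step 11
Reactants: 17 3-(benzyloxy)-6-[(S,E)-2-(benzyloxymethyl)-5-(trimethylsilyl)pent-3-en-1-yl]-2,4-dimethoxybenzaldehyde; 18 2,6-dimethoxyphenol
Product: 21 4-[(1R,2S,3S)-7-(benzyloxy)-3-(benzyloxymethyl)-6,8-dimethoxy-2-vinyl-1,2,3,4-tetrahydronaphthalen-1-yl]-2,6-dimethoxyphenol, via tetralin-1-ol 19 (not isolated), via C1 benzylic cation 20 (not isolated)
Conditions: BF3·OEt2 (1.5 equiv), CH2Cl2, −78 °C; then 18 (5 equiv), −78 → −10 °C; aq NaHCO3
Reagents that add atoms: none
Why: BF3 activates the aldehyde of 17 and the γ-carbon of the allylsilane (future C2) attacks C1 with loss of silicon as Me3SiF (intramolecular Hosomi–Sakurai reaction), closing ring B by 6-exo-trig attack on the carbonyl to give boron-bound tetralin-1-ol 19. On warming, the C1–O bond ionises because cation 20 is benzylic and conjugated with the C8 (ortho) and C6 (para) methoxy groups of ring A, and 18 is alkylated at its para carbon (Friedel–Crafts reaction). Both events are known reaction types on these substrate classes (allylsilane–aryl aldehyde cyclisation; acid-mediated arylation of electron-rich benzylic alcohols by phenols) and are only run here in one flask under one Lewis acid. C2 is set in a chair-like transition state in which the C3 benzyloxymethyl group and the exocyclic part of the allyl unit are equatorial and the allylic C3–H eclipses the alkene, which gives 2,3-trans from either alkene geometry. C1 is set when the arene adds to the planar cation on the face opposite the neighbouring C2 vinyl group, which gives 1,2-trans whatever the configuration of the hydroxyl in 19. The step needs arylation to outrun proton loss to the 1,2-dihydronaphthalene, the phenol to react through C4 and the allylsilane to survive until it cyclises; a large excess of 18 added only after ring closure at −78 °C, the conjugation of the para carbon with the free hydroxyl together with its low hindrance, and the absence of any free hydroxyl in 17 (C7 and C3a are benzyl ethers) should secure this.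

Step 12
Reactants: 21 4-[(1R,2S,3S)-7-(benzyloxy)-3-(benzyloxymethyl)-6,8-dimethoxy-2-vinyl-1,2,3,4-tetrahydronaphthalen-1-yl]-2,6-dimethoxyphenol
Product: 22 (1R,2S,3S)-7-(benzyloxy)-1-[4-(benzyloxy)-3,5-dimethoxyphenyl]-3-(benzyloxymethyl)-6,8-dimethoxy-2-vinyl-1,2,3,4-tetrahydronaphthalene
Conditions: BnBr, K2CO3, DMF, rt
Reagents that add atoms: benzyl bromide, BrCc1ccccc1
Why: Williamson etherification of the only free hydroxyl; the electron-rich phenol must be masked before the periodate oxidation and the sulfation.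

Step 13
Reactants: 22 (1R,2S,3S)-7-(benzyloxy)-1-[4-(benzyloxy)-3,5-dimethoxyphenyl]-3-(benzyloxymethyl)-6,8-dimethoxy-2-vinyl-1,2,3,4-tetrahydronaphthalene
Product: 24 [(1R,2S,3S)-7-(benzyloxy)-1-[4-(benzyloxy)-3,5-dimethoxyphenyl]-3-(benzyloxymethyl)-6,8-dimethoxy-1,2,3,4-tetrahydronaphthalen-2-yl]methanol, via aldehyde 23 (not isolated)
Conditions: OsO4 (2 mol %), NaIO4, 2,6-lutidine, dioxane/H2O, rt; aqueous extraction; then NaBH4, MeOH/THF, 0 °C
Reagents that add atoms: osmium tetroxide (catalytic, reoxidised by periodate), O=[Os](=O)(=O)=O; sodium periodate, [Na+].[O-]I(=O)(=O)=O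
Why: Lemieux–Johnson cleavage (dihydroxylation, then glycol cleavage) of the only alkene removes the terminal carbon, and immediate borohydride reduction of the crude C2 aldehyde gives C2a–OH before the α-centre, already in the favoured all-trans arrangement, can epimerise.

Step 14
Reactants: 24 [(1R,2S,3S)-7-(benzyloxy)-1-[4-(benzyloxy)-3,5-dimethoxyphenyl]-3-(benzyloxymethyl)-6,8-dimethoxy-1,2,3,4-tetrahydronaphthalen-2-yl]methanol
Product: 26 sodium [(1R,2S,3S)-7-(benzyloxy)-1-[4-(benzyloxy)-3,5-dimethoxyphenyl]-3-(benzyloxymethyl)-6,8-dimethoxy-1,2,3,4-tetrahydronaphthalen-2-yl]methyl sulfate, via pyridinium sulfate 25 (not isolated)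
Conditions: SO3·pyridine, pyridine, rt → 40 °C; then aq NaHCO3
Reagents that add atoms: sulfur trioxide–pyridine complex, O=S(=O)=O.c1ccncc1; sodium hydrogen carbonate, [Na+].OC(=O)[O-]
Why: O-sulfation of the only free hydroxyl by the sulfur trioxide–amine complex; exchange to the sodium salt removes pyridine, which would slow the benzyl ether hydrogenolysis that follows.

Step 15
Reactants: 26 sodium [(1R,2S,3S)-7-(benzyloxy)-1-[4-(benzyloxy)-3,5-dimethoxyphenyl]-3-(benzyloxymethyl)-6,8-dimethoxy-1,2,3,4-tetrahydronaphthalen-2-yl]methyl sulfate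
Product: 28 [(1R,2S,3S)-7-hydroxy-1-(4-hydroxy-3,5-dimethoxyphenyl)-3-(hydroxymethyl)-6,8-dimethoxy-1,2,3,4-tetrahydronaphthalen-2-yl]methyl hydrogen sulfate, via target sodium salt 27 (not isolated)
Conditions: H2 (1 atm), Pd/C, MeOH/THF, rt; filter; then HCl (1.0 equiv), H2O, 0 °C; C18 desalting, freeze-drying
Reagents that add atoms: none
Why: Catalytic hydrogenolysis removes the two aryl benzyl ethers and the alkyl benzyl ether while a sulfate monoester salt is inert to hydrogen on palladium and no stereocentre is touched; one equivalent of acid in the cold then gives the hydrogen sulfate as drawn.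

Compound list
1 | syringaldehyde (4-hydroxy-3,5-dimethoxybenzaldehyde) | COc1cc(C=O)cc(OC)c1O | starting material
2 | 4-(benzyloxy)-3,5-dimethoxybenzaldehyde | COc1cc(C=O)cc(OC)c1OCc1ccccc1 | intermediate
3 | 4-(benzyloxy)-2-bromo-3,5-dimethoxybenzaldehyde | COc1cc(C=O)c(Br)c(OC)c1OCc1ccccc1 | intermediate
4 | [4-(benzyloxy)-2-bromo-3,5-dimethoxyphenyl]methanol | COc1cc(CO)c(Br)c(OC)c1OCc1ccccc1 | intermediate
5 | 4-(benzyloxy)-2-bromo-1-(bromomethyl)-3,5-dimethoxybenzene | COc1cc(CBr)c(Br)c(OC)c1OCc1ccccc1 | intermediate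
6 | (S)-4-benzyloxazolidin-2-one | O=C1N[C@@H](Cc2ccccc2)CO1 | starting material
7 | (E)-but-2-enoyl chloride (crotonyl chloride) | C/C=C/C(=O)Cl | starting material
8 | N-lithiated (S)-4-benzyloxazolidin-2-one | [Li+].O=C1[N-][C@@H](Cc2ccccc2)CO1 | intermediate (not isolated)
9 | (S)-4-benzyl-3-[(E)-but-2-enoyl]oxazolidin-2-one | C/C=C/C(=O)N1C(=O)OC[C@@H]1Cc1ccccc1 | intermediate
10 | sodium (1Z)-1-[(S)-4-benzyl-2-oxooxazolidin-3-yl]buta-1,3-dien-1-olate | [Na+].[O-]/C(=C\C=C)N1C(=O)OC[C@@H]1Cc1ccccc1 | intermediate (not isolated)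
11 | (S)-4-benzyl-3-[(S)-2-{[4-(benzyloxy)-2-bromo-3,5-dimethoxyphenyl]methyl}but-3-enoyl]oxazolidin-2-one | COc1c(Br)c(C[C@H](C(=O)N2C(=O)OC[C@@H]2Cc2ccccc2)C=C)cc(OC)c1OCc1ccccc1 | intermediate
12 | (S)-2-{[4-(benzyloxy)-2-bromo-3,5-dimethoxyphenyl]methyl}but-3-en-1-ol | COc1c(Br)c(C[C@H](CO)C=C)cc(OC)c1OCc1ccccc1 | intermediate
13 | 4-(benzyloxy)-1-[(S)-2-(benzyloxymethyl)but-3-en-1-yl]-2-bromo-3,5-dimethoxybenzene | COc1c(Br)c(C[C@H](COCc2ccccc2)C=C)cc(OC)c1OCc1ccccc1 | intermediate
14 | allyltrimethylsilane | C=CC[Si](C)(C)C | starting material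
15 | 4-(benzyloxy)-1-[(S,E)-2-(benzyloxymethyl)-5-(trimethylsilyl)pent-3-en-1-yl]-2-bromo-3,5-dimethoxybenzene | COc1c(Br)c(C[C@H](COCc2ccccc2)/C=C/C[Si](C)(C)C)cc(OC)c1OCc1ccccc1 | intermediate
16 | aryllithium from 15 (lithium in place of bromine) | [Li]c1c(C[C@H](COCc2ccccc2)/C=C/C[Si](C)(C)C)cc(OC)c(OCc2ccccc2)c1OC | intermediate (not isolated)
17 | 3-(benzyloxy)-6-[(S,E)-2-(benzyloxymethyl)-5-(trimethylsilyl)pent-3-en-1-yl]-2,4-dimethoxybenzaldehyde | O=Cc1c(C[C@H](COCc2ccccc2)/C=C/C[Si](C)(C)C)cc(OC)c(OCc2ccccc2)c1OC | intermediate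
18 | 2,6-dimethoxyphenol | COc1cccc(OC)c1O | starting material
19 | (2R,3S)-7-(benzyloxy)-3-(benzyloxymethyl)-6,8-dimethoxy-2-vinyl-1,2,3,4-tetrahydronaphthalen-1-ol, boron-bound, both C1 epimers | OC1c2c(cc(OC)c(OCc3ccccc3)c2OC)C[C@H](COCc3ccccc3)[C@H]1C=C | intermediate (not isolated)
20 | C1 benzylic cation of the 2,3-trans tetralin (C2 and C3 as in 19) | [CH+]1c2c(cc(OC)c(OCc3ccccc3)c2OC)C[C@H](COCc3ccccc3)[C@H]1C=C | intermediate (not isolated)
21 | 4-[(1R,2S,3S)-7-(benzyloxy)-3-(benzyloxymethyl)-6,8-dimethoxy-2-vinyl-1,2,3,4-tetrahydronaphthalen-1-yl]-2,6-dimethoxyphenol | COc1cc([C@@H]2c3c(cc(OC)c(OCc4ccccc4)c3OC)C[C@H](COCc4ccccc4)[C@H]2C=C)cc(OC)c1O | intermediate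
22 | (1R,2S,3S)-7-(benzyloxy)-1-[4-(benzyloxy)-3,5-dimethoxyphenyl]-3-(benzyloxymethyl)-6,8-dimethoxy-2-vinyl-1,2,3,4-tetrahydronaphthalene | COc1cc([C@@H]2c3c(cc(OC)c(OCc4ccccc4)c3OC)C[C@H](COCc4ccccc4)[C@H]2C=C)cc(OC)c1OCc1ccccc1 | intermediate
23 | (1R,2S,3S)-7-(benzyloxy)-1-[4-(benzyloxy)-3,5-dimethoxyphenyl]-3-(benzyloxymethyl)-6,8-dimethoxy-1,2,3,4-tetrahydronaphthalene-2-carbaldehyde | COc1cc([C@@H]2c3c(cc(OC)c(OCc4ccccc4)c3OC)C[C@H](COCc4ccccc4)[C@H]2C=O)cc(OC)c1OCc1ccccc1 | intermediate (not isolated)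
24 | [(1R,2S,3S)-7-(benzyloxy)-1-[4-(benzyloxy)-3,5-dimethoxyphenyl]-3-(benzyloxymethyl)-6,8-dimethoxy-1,2,3,4-tetrahydronaphthalen-2-yl]methanol | COc1cc([C@@H]2c3c(cc(OC)c(OCc4ccccc4)c3OC)C[C@H](COCc4ccccc4)[C@H]2CO)cc(OC)c1OCc1ccccc1 | intermediate
25 | pyridinium salt of the C2a sulfate of 24 | COc1cc([C@@H]2c3c(cc(OC)c(OCc4ccccc4)c3OC)C[C@H](COCc4ccccc4)[C@H]2COS(=O)(=O)[O-])cc(OC)c1OCc1ccccc1.c1cc[nH+]cc1 | intermediate (not isolated)
26 | sodium [(1R,2S,3S)-7-(benzyloxy)-1-[4-(benzyloxy)-3,5-dimethoxyphenyl]-3-(benzyloxymethyl)-6,8-dimethoxy-1,2,3,4-tetrahydronaphthalen-2-yl]methyl sulfate | COc1cc([C@@H]2c3c(cc(OC)c(OCc4ccccc4)c3OC)C[C@H](COCc4ccccc4)[C@H]2COS(=O)(=O)[O-])cc(OC)c1OCc1ccccc1.[Na+] | intermediate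
27 | sodium salt of the target | COc1cc([C@@H]2c3c(cc(OC)c(O)c3OC)C[C@H](CO)[C@H]2COS(=O)(=O)[O-])cc(OC)c1O.[Na+] | intermediate (not isolated)
28 | [(1R,2S,3S)-7-hydroxy-1-(4-hydroxy-3,5-dimethoxyphenyl)-3-(hydroxymethyl)-6,8-dimethoxy-1,2,3,4-tetrahydronaphthalen-2-yl]methyl hydrogen sulfate | COc1cc([C@@H]2c3c(cc(OC)c(O)c3OC)C[C@H](CO)[C@H]2COS(=O)(=O)O)cc(OC)c1O | target

Total step count: 15. Longest linear sequence: 14 steps (steps 1–4 and 6–15 from syringaldehyde; step 5 is the side branch).

Steps most likely to fail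

1. Step 11. After ring closure the C1 cation may lose the C2 proton to give the conjugated 1,2-dihydronaphthalene faster than it is arylated, which also erases C2. The allylsilane may instead be protodesilylated before it cyclises, or the arene may add on the wrong face. The fallback reverses the order of the two bond formations and sets out from 17. 2-(Benzyloxy)-5-bromo-1,3-dimethoxybenzene F1 would be made from commercial 4-bromo-2,6-dimethoxyphenol with BnBr and K2CO3. Bromine–lithium exchange (n-BuLi, THF, −78 °C) turns it into [4-(benzyloxy)-3,5-dimethoxyphenyl]lithium F2, which adds to the aldehyde of 17 to give the diarylmethanol F3 as a mixture of carbinol epimers. With BF3·OEt2 in CH2Cl2 at −78 °C, F3 ionises to a diarylmethyl cation that has no β-hydrogen, so elimination is excluded. The pendant allylsilane should then close ring B at C1–C2 (cation–allylsilane cyclisation) through a chair with the pendant aryl, the C3 arm and the alkenyl terminus all equatorial. This delivers benzyl ether 22 directly, where the route is rejoined, and step 12 falls away.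

2. Step 6. The dienolate may be alkylated partly at its γ-carbon, the β,γ-alkene of the product may drift back into conjugation with loss of the new stereocentre, or facial control may be eroded. The fallback sets the same stereocentre by a saturated-enolate alkylation and sets out from 3.
   - Condensation of 3 with Meldrum's acid in HCO2H/Et3N at 100 °C (Knoevenagel condensation, transfer hydrogenation, decarboxylation) gives 3-[4-(benzyloxy)-2-bromo-3,5-dimethoxyphenyl]propanoic acid F4.
   - Mixed-anhydride coupling with 6 (pivaloyl chloride, Et3N, LiCl, THF) gives (S)-4-benzyl-3-{3-[4-(benzyloxy)-2-bromo-3,5-dimethoxyphenyl]propanoyl}oxazolidin-2-one F5.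
   - Soft enolisation with TiCl4 and i-Pr2NEt in CH2Cl2 at 0 °C and alkylation by benzyl chloromethyl ether, anti to the auxiliary benzyl group, gives (S)-4-benzyl-3-[(R)-3-(benzyloxy)-2-{[4-(benzyloxy)-2-bromo-3,5-dimethoxyphenyl]methyl}propanoyl]oxazolidin-2-one F6.
   - LiBH4 gives (S)-3-(benzyloxy)-2-{[4-(benzyloxy)-2-bromo-3,5-dimethoxyphenyl]methyl}propan-1-ol F7.
   - Dess–Martin oxidation gives (R)-3-(benzyloxy)-2-{[4-(benzyloxy)-2-bromo-3,5-dimethoxyphenyl]methyl}propanal F8, which is methylenated at once with Ph3P=CH2 (Wittig reaction) to give 13, where the route is rejoined.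

3. Step 13. This is the only oxidation on the fully assembled, electron-rich skeleton: the C2 aldehyde may epimerise or be over-oxidised while it sits in the aqueous oxidant mixture, or periodate may attack the arenes. The fallback separates hydroxylation from cleavage and sets out from 22. Dihydroxylation with catalytic K2OsO2(OH)4 and N-methylmorpholine N-oxide in acetone/H2O gives the isolable 1-[(1R,2S,3S)-7-(benzyloxy)-1-[4-(benzyloxy)-3,5-dimethoxyphenyl]-3-(benzyloxymethyl)-6,8-dimethoxy-1,2,3,4-tetrahydronaphthalen-2-yl]ethane-1,2-diol F9 (both carbinol epimers). F9 is cleaved with Pb(OAc)4 in dry CH2Cl2 at 0 °C, and the filtered solution of aldehyde 23 is reduced immediately with NaBH4 in MeOH to give 24, where the route is rejoined.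

Further compounds
F1 | step 11 | 2-(benzyloxy)-5-bromo-1,3-dimethoxybenzene | COc1cc(Br)cc(OC)c1OCc1ccccc1
F2 | step 11 | [4-(benzyloxy)-3,5-dimethoxyphenyl]lithium | [Li]c1cc(OC)c(OCc2ccccc2)c(OC)c1
F3 | step 11 | [4-(benzyloxy)-3,5-dimethoxyphenyl]{3-(benzyloxy)-6-[(S,E)-2-(benzyloxymethyl)-5-(trimethylsilyl)pent-3-en-1-yl]-2,4-dimethoxyphenyl}methanol, both carbinol epimers | OC(c1cc(OC)c(OCc2ccccc2)c(OC)c1)c1c(C[C@H](COCc2ccccc2)/C=C/C[Si](C)(C)C)cc(OC)c(OCc2ccccc2)c1OC
F4 | step 6 | 3-[4-(benzyloxy)-2-bromo-3,5-dimethoxyphenyl]propanoic acid | COc1c(Br)c(CCC(=O)O)cc(OC)c1OCc1ccccc1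
F5 | step 6 | (S)-4-benzyl-3-{3-[4-(benzyloxy)-2-bromo-3,5-dimethoxyphenyl]propanoyl}oxazolidin-2-one | COc1c(Br)c(CCC(=O)N2C(=O)OC[C@@H]2Cc2ccccc2)cc(OC)c1OCc1ccccc1
F6 | step 6 | (S)-4-benzyl-3-[(R)-3-(benzyloxy)-2-{[4-(benzyloxy)-2-bromo-3,5-dimethoxyphenyl]methyl}propanoyl]oxazolidin-2-one | COc1c(Br)c(C[C@H](COCc2ccccc2)C(=O)N2C(=O)OC[C@@H]2Cc2ccccc2)cc(OC)c1OCc1ccccc1
F7 | step 6 | (S)-3-(benzyloxy)-2-{[4-(benzyloxy)-2-bromo-3,5-dimethoxyphenyl]methyl}propan-1-ol | COc1c(Br)c(C[C@H](COCc2ccccc2)CO)cc(OC)c1OCc1ccccc1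
F8 | step 6 | (R)-3-(benzyloxy)-2-{[4-(benzyloxy)-2-bromo-3,5-dimethoxyphenyl]methyl}propanal | COc1c(Br)c(C[C@H](COCc2ccccc2)C=O)cc(OC)c1OCc1ccccc1
F9 | step 13 | 1-[(1R,2S,3S)-7-(benzyloxy)-1-[4-(benzyloxy)-3,5-dimethoxyphenyl]-3-(benzyloxymethyl)-6,8-dimethoxy-1,2,3,4-tetrahydronaphthalen-2-yl]ethane-1,2-diol, both carbinol epimers | COc1cc([C@@H]2c3c(cc(OC)c(OCc4ccccc4)c3OC)C[C@H](COCc4ccccc4)[C@H]2C(O)CO)cc(OC)c1OCc1ccccc1
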